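The route rests on the bond between C8 of one 5,7-dimethoxycoumarin and the allylic carbon C2 of the cyclohexene ring (C1 bears the carbinol side chain, C3=C4 is the alkene, C6 the gem-dimethyl carbon). The key step exploits the fact that C2 lies next to the C3=C4 double bond and 1,3 to the oxygen of the exocyclic carbinol on C1: both positions are first tied into a cis-fused six-membered cyclic carbonate. Zerovalent palladium ionises its allylic C2–O bond, carbon dioxide leaves, and a coumarin-8-ylboronic acid is coupled at C2 with inversion. One operation thus joins the halves, sets the trans C1/C2 relationship and frees the carbinol. The carbonate stems from an asymmetric syn-aldol of isophorone with 8-formyl-5,7-dimethoxycoumarin.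

Key step: step 8

Assumption: the (4R)-configured oxazaborolidinone catalyst of step 3 is taken to direct the nucleophile to the Si face of aldehyde 2, by analogy with the facial preference of this catalyst class towards aromatic aldehydes; if the sense proves opposite, its mirror image is used.

**Step 1**
Reactants: 1 5,7-dimethoxy-2H-chromen-2-one (citropten)
Product: 2 5,7-dimethoxy-2-oxo-2H-chromene-8-carbaldehyde
Conditions: POCl3, DMF, 0 to 70 °C; then ice-water
Reagents that add atoms: N,N-dimethylformamide CN(C)C=O; water O
Why: Vilsmeier–Haack formylation should take place at C8, which is para to the 5-methoxy group and ortho to the 7-methoxy group and the ring oxygen, and so is the most nucleophilic and least hindered CH of the benzenoid ring (C6 has only the weakly donating lactone oxygen para).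

**Step 2**
Reactants: 3 3,5,5-trimethylcyclohex-2-en-1-one (isophorone)
Product: 4 trimethyl[(3,3,5-trimethylcyclohexa-1,5-dien-1-yl)oxy]silane
Conditions: LiN(iPr)2, THF, −78 °C; Me3SiCl, −78 °C to rt
Reagents that add atoms: chlorotrimethylsilane C[Si](C)(C)Cl
Why: Kinetic enolisation at the alpha-prime CH2 gives the cross-conjugated lithium dienolate, which is O-silylated (silyl enol ether formation).

**Step 3**
Reactants: 2 5,7-dimethoxy-2-oxo-2H-chromene-8-carbaldehyde; 4 trimethyl[(3,3,5-trimethylcyclohexa-1,5-dien-1-yl)oxy]silane
Product: 6 (6S)-6-[(S)-(5,7-dimethoxy-2-oxo-2H-chromen-8-yl)(hydroxy)methyl]-3,5,5-trimethylcyclohex-2-en-1-one, via trimethylsilyl ether of the aldol 5 (not isolated)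
Conditions: (4R)-2-butyl-4-(1H-indol-3-ylmethyl)-3-(4-methylbenzenesulfonyl)-1,3,2-oxazaborolidin-5-one (20 mol%), EtCN, −78 °C; then 10% aq. citric acid, THF, 0 °C
Reagents that add atoms: none
Why: Catalytic asymmetric Mukaiyama aldol addition, in which the boron Lewis acid binds the aldehyde and shields one face so that the enol ether terminus should attack the Si face (S carbinol), while the open antiperiplanar transition state of the cyclic E-enol ether favours the syn aldol and thereby fixes the ring stereocentre as S.

**Step 4**
Reactants: 6 (6S)-6-[(S)-(5,7-dimethoxy-2-oxo-2H-chromen-8-yl)(hydroxy)methyl]-3,5,5-trimethylcyclohex-2-en-1-one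
Product: 8 8-{(S)-hydroxy[(1R,2S)-2-hydroxy-4,6,6-trimethylcyclohex-3-en-1-yl]methyl}-5,7-dimethoxy-2H-chromen-2-one, via diethylboron chelate 7 (not isolated)
Conditions: Et2BOMe, THF/MeOH 4:1, −78 °C; NaBH4, −78 °C; then AcOH, co-evaporation from MeOH
Reagents that add atoms: none
Why: Narasaka–Prasad 1,3-syn reduction, in which chelate 7 holds the side chain pseudo-equatorial and borohydride should add 1,2 to the enone carbonyl from the face opposite the axial methyl group of the neighbouring gem-dimethyl carbon, placing the new hydroxyl (S) cis to the side chain and 1,3-syn to the carbinol.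

**Step 5**
Reactants: 8 8-{(S)-hydroxy[(1R,2S)-2-hydroxy-4,6,6-trimethylcyclohex-3-en-1-yl]methyl}-5,7-dimethoxy-2H-chromen-2-one
Product: 9 (4S,4aR,8aS)-4-(5,7-dimethoxy-2-oxo-2H-chromen-8-yl)-5,5,7-trimethyl-4a,5,6,8a-tetrahydro-4H-1,3-benzodioxin-2-one
Conditions: 1,1'-carbonyldiimidazole, DMAP (cat.), THF, 60 °C
Reagents that add atoms: 1,1'-carbonyldiimidazole O=C(n1ccnc1)n1ccnc1
Why: Carbonylation of the 1,3-diol by two acyl substitutions closes the cis-fused 1,3-dioxan-2-one without touching a stereocentre.

**Step 6**
Reactants: 1 5,7-dimethoxy-2H-chromen-2-one (citropten)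
Product: 10 8-iodo-5,7-dimethoxy-2H-chromen-2-one
Conditions: N-iodosuccinimide, CF3CO2H (cat.), MeCN, rt
Reagents that add atoms: N-iodosuccinimide O=C1CCC(=O)N1I
Why: Electrophilic aromatic iodination should occur at C8, the position para to the 5-methoxy group, for the reason given in step 1.

**Step 7**
Reactants: 10 8-iodo-5,7-dimethoxy-2H-chromen-2-one
Product: 11 (5,7-dimethoxy-2-oxo-2H-chromen-8-yl)boronic acid
Conditions: B2(OH)4, Pd(OAc)2 (2 mol%), XPhos (2-dicyclohexylphosphino-2',4',6'-triisopropylbiphenyl, 4 mol%), KOAc, EtOH, 80 °C
Reagents that add atoms: tetrahydroxydiboron OB(O)B(O)O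
Why: Miyaura-type palladium-catalysed borylation of the aryl iodide with tetrahydroxydiboron should give the free boronic acid directly, the bulky biarylphosphine being chosen for the doubly ortho-substituted iodide.

**Step 8**
Reactants: 9 (4S,4aR,8aS)-4-(5,7-dimethoxy-2-oxo-2H-chromen-8-yl)-5,5,7-trimethyl-4a,5,6,8a-tetrahydro-4H-1,3-benzodioxin-2-one; 11 (5,7-dimethoxy-2-oxo-2H-chromen-8-yl)boronic acid
Product: 12 8-{(S)-[(1S,2R)-2-(5,7-dimethoxy-2-oxo-2H-chromen-8-yl)-4,6,6-trimethylcyclohex-3-en-1-yl](hydroxy)methyl}-5,7-dimethoxy-2H-chromen-2-one (CNP0324863.2)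
Conditions: Pd2(dba)3·CHCl3 (dba = dibenzylideneacetone, 2.5 mol%), SPhos (2-dicyclohexylphosphino-2',6'-dimethoxybiphenyl, 6 mol%), 11 (2 equiv), THF, 50 °C, no added base
Reagents that add atoms: none
Why: Zerovalent palladium ionises the pseudo-axial allylic C–O bond of carbonate 9 from the face opposite to oxygen, carbon dioxide is lost, and the alkoxide of the resulting zwitterionic π-allylpalladium species activates boronic acid 11 so that the aryl group passes to palladium and reductive elimination forms the aryl–C2 bond on the metal-bearing face. The closest known reaction type is the base-free Suzuki–Miyaura-type allyl–aryl coupling of allylic carbonates and of vinyl-substituted cyclic carbonates with arylboronic acids (Tsuji–Trost ionisation followed by inner-sphere arylation). No ring is closed; the temporary 1,3-dioxan-2-one ring is opened, which releases the carbinol as the free alcohol. The new stereocentre C2 is controlled by the stereospecific net inversion of this sequence (ionisation with inversion, aryl delivery with retention) relative to the carbonate oxygen that step 4 placed cis to the side chain, so the aryl group should end trans to the side chain with the R configuration. The step needs site selectivity between the two allyl termini, secured because coupling at the methyl-bearing C4 would create a quaternary benzylic carbon whereas C2 is a CH, and it needs chemoselectivity for the allylic over the benzylic C–O bond, which zerovalent palladium provides. The neutral conditions also spare the acid-sensitive electron-rich benzylic carbinol and both lactones.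

**Compound list**
1 | 5,7-dimethoxy-2H-chromen-2-one (citropten) | COc1cc(OC)c2ccc(=O)oc2c1 | starting material
2 | 5,7-dimethoxy-2-oxo-2H-chromene-8-carbaldehyde | COc1cc(OC)c2ccc(=O)oc2c1C=O | intermediate
3 | 3,5,5-trimethylcyclohex-2-en-1-one (isophorone) | CC1=CC(=O)CC(C)(C)C1 | starting material
4 | trimethyl[(3,3,5-trimethylcyclohexa-1,5-dien-1-yl)oxy]silane | CC1=CC(O[Si](C)(C)C)=CC(C)(C)C1 | intermediate
5 | (6S)-6-[(S)-(5,7-dimethoxy-2-oxo-2H-chromen-8-yl)(trimethylsilyloxy)methyl]-3,5,5-trimethylcyclohex-2-en-1-one (not isolated) | COc1cc(OC)c2ccc(=O)oc2c1[C@@H](O[Si](C)(C)C)[C@H]1C(=O)C=C(C)CC1(C)C | intermediate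
6 | (6S)-6-[(S)-(5,7-dimethoxy-2-oxo-2H-chromen-8-yl)(hydroxy)methyl]-3,5,5-trimethylcyclohex-2-en-1-one | COc1cc(OC)c2ccc(=O)oc2c1[C@@H](O)[C@H]1C(=O)C=C(C)CC1(C)C | intermediate
7 | (6S)-6-[(S)-(diethylboryloxy)(5,7-dimethoxy-2-oxo-2H-chromen-8-yl)methyl]-3,5,5-trimethylcyclohex-2-en-1-one, boron coordinated by the ketone oxygen (not isolated) | COc1cc(OC)c2ccc(=O)oc2c1[C@@H](OB(CC)CC)[C@H]1C(=O)C=C(C)CC1(C)C | intermediate
8 | 8-{(S)-hydroxy[(1R,2S)-2-hydroxy-4,6,6-trimethylcyclohex-3-en-1-yl]methyl}-5,7-dimethoxy-2H-chromen-2-one | COc1cc(OC)c2ccc(=O)oc2c1[C@@H](O)[C@H]1[C@@H](O)C=C(C)CC1(C)C | intermediate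
9 | (4S,4aR,8aS)-4-(5,7-dimethoxy-2-oxo-2H-chromen-8-yl)-5,5,7-trimethyl-4a,5,6,8a-tetrahydro-4H-1,3-benzodioxin-2-one | COc1cc(OC)c2ccc(=O)oc2c1[C@@H](OC(=O)O5)[C@H]1[C@@H]5C=C(C)CC1(C)C | intermediate
10 | 8-iodo-5,7-dimethoxy-2H-chromen-2-one | COc1cc(OC)c2ccc(=O)oc2c1I | intermediate
11 | (5,7-dimethoxy-2-oxo-2H-chromen-8-yl)boronic acid | COc1cc(OC)c2ccc(=O)oc2c1B(O)O | intermediate
12 | 8-{(S)-[(1S,2R)-2-(5,7-dimethoxy-2-oxo-2H-chromen-8-yl)-4,6,6-trimethylcyclohex-3-en-1-yl](hydroxy)methyl}-5,7-dimethoxy-2H-chromen-2-one | COc1cc(OC)c2ccc(=O)oc2c1[C@@H](O)[C@H]1[C@H](c2c(OC)cc(OC)c3ccc(=O)oc23)C=C(C)CC1(C)C | target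

Total step count: 8. Longest linear sequence: 5 steps (steps 1 or 2, then 3, 4, 5, 8).

**Steps most likely to fail**

Step 8. Aryl transfer from the doubly ortho-oxygenated boronic acid may be slow, so that β-hydride loss from the π-allylpalladium intermediate (to cyclohexadienes) or protodeboronation overtakes the coupling. The fallback sets out from carbonate 9 and uses citropten 1 itself as the nucleophile: under BF3·OEt2 in CH2Cl2 at −40 °C the allylic C–O bond ionises to the cyclohexenyl cation, C8 of excess 1 should attack C2 anti to the side chain in a Friedel–Crafts allylation of the kind used for acid-mediated terpenylation of electron-rich arenes, carbon dioxide is lost, and the route is rejoined at target 12. This fallback makes no new compound (F0).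

Step 3. Addition to the electron-rich, doubly ortho-substituted aldehyde at the neopentyl-type enol ether carbon may be sluggish, and binding of the boron catalyst to the lactone carbonyl may erode facial control. The fallback sets out from isophorone 3 and activates the nucleophile instead of the aldehyde: LiN(iPr)2 in THF at −78 °C followed by ClSi(OMe)3 gives trimethoxy[(3,3,5-trimethylcyclohexa-1,5-dien-1-yl)oxy]silane F1, which is added to aldehyde 2 with AgF and the appropriate enantiomer of 2,2'-bis(di-p-tolylphosphino)-1,1'-binaphthyl in MeOH at −78 to −20 °C. This fluoride-activated silicon enolate aldol is syn-selective irrespective of enol ether geometry and comes back to the route at aldol 6.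

Step 7. Protodeboronation or hydrodeiodination may compete during borylation of the hindered, electron-rich iodide in hot ethanol. The fallback sets out from iodide 10 and avoids boron: zinc insertion (Zn dust, LiCl, THF, 50 °C) gives (5,7-dimethoxy-2-oxo-2H-chromen-8-yl)zinc iodide F2, which is coupled directly with carbonate 9 under the palladium catalyst of step 8 in a Negishi-type allyl–aryl coupling, with the same inversion at C2, and comes back to the route at target 12.

**Further compounds**
F0 | step 8 | none | none
F1 | step 3 | trimethoxy[(3,3,5-trimethylcyclohexa-1,5-dien-1-yl)oxy]silane | CC1=CC(O[Si](OC)(OC)OC)=CC(C)(C)C1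
F2 | step 7 | (5,7-dimethoxy-2-oxo-2H-chromen-8-yl)zinc iodide | COc1cc(OC)c2ccc(=O)oc2c1[Zn]I
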